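## Retrosynthetic overview

1. The target is disconnected by double dehydrogenation to a C2-symmetric bis-enone: two octal-2-ones joined C1–C1'. The future biaryl bond is carried in as a CH2–CH2 unit and is never made by aryl–aryl coupling.
2. The bis-enone is disconnected by a two-directional Robinson annulation to 2 × tetrahydrocarvone and 2,7-dimethylocta-1,7-diene-3,6-dione. Both rings B and four C–C bonds form in one operation (key step).
3. The dienedione comes from oxidative enolate dimerisation of 3-methylbut-3-en-2-one. Tetrahydrocarvone comes from (R)-carvone, which supplies ring A and the isopropyl stereocentre.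
4. Ring order: rings A are bought (carvone), both rings B are closed together, then both are aromatised together. The CH–CH3 centres are set by A(1,3) strain in the key step.

Assumption: the target SMILES carries no descriptor for the biaryl axis, so the axis is taken as unspecified; the route fixes only the four stereocentres (5S,5'S,8S,8'S).

Locants in the text are those of the binaphthalene skeleton of the target: C1 biaryl carbon, C2 C–OH, C3 C–CH3, C4 aromatic CH, C5 CH–iPr, C8 CH–CH3.

## Route

Step 1
Reactants: 1 (R)-(−)-carvone
Product: 2 (2RS,5R)-2-methyl-5-(propan-2-yl)cyclohexan-1-one (tetrahydrocarvone)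
Conditions: H2 (1 atm), 10% Pd/C, EtOAc, rt
Reagents that add atoms: none
Why: Heterogeneous catalytic hydrogenation saturates the isopropenyl and enone C=C bonds and leaves the ketone, the carvone stereocentre is not involved and is retained, and the new methyl-bearing centre is left as an epimer mixture because it is re-set in step 3.

Step 2
Reactants: 3 3-methylbut-3-en-2-one (two molecules)
Product: 5 2,7-dimethylocta-1,7-diene-3,6-dione, via lithium 3-methylbuta-1,3-dien-2-olate 4 (not isolated)
Conditions: LiN(iPr)2 (1.05 equiv), THF, −78 °C; then CuCl2 (1.1 equiv), DMF, −78 °C to rt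
Reagents that add atoms: none
Why: Kinetic deprotonation of the acetyl CH3 gives the cross-conjugated lithium dienolate, which CuCl2 (divalent copper) oxidises to the α-keto radical that dimerises at its CH2 terminus (Saegusa-type oxidative enolate homocoupling to a 1,4-diketone); no stereocentre is formed.

Step 3
Reactants: 2 (2RS,5R)-2-methyl-5-(propan-2-yl)cyclohexan-1-one (2.4 equiv); 5 2,7-dimethylocta-1,7-diene-3,6-dione (1 equiv)
Product: 8 bis-octalone (4aS,4a'S,5S,5'S,8S,8'S)-3,3',8,8'-tetramethyl-5,5'-di(propan-2-yl)-4,4',4a,4a',5,5',6,6',7,7',8,8'-dodecahydro-[1,1'-binaphthalene]-2,2'(3H,3'H)-dione, via pyrrolidine enamine 6 (not isolated), via tetraketone 7 (not isolated)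
Conditions: pyrrolidine (2.6 equiv), TsOH (cat.), toluene, reflux, Dean–Stark, then concentrate; 5, dioxane, reflux; then AcOH, CH3CO2Na, H2O, reflux
Reagents that add atoms: none
Why: Proposed new method: a two-directional Stork enamine Michael addition/Robinson annulation, whose closest known reaction type is the enamine Robinson annulation of 2-methylcyclohexanone with ethyl vinyl ketone; the less substituted enamine 6 adds through its CH carbon to both isopropenyl-ketone termini of 5, and on buffered hydrolysis the pyrrolidinium acetate activates only the CH2 α-carbons of the central 1,4-diketone (less substituted enamines), so each closes onto its own ring ketone to give the six-membered enone instead of the cyclopentenone that would need the branched α-carbon, forming both rings B and four C–C bonds in one pot; the C8 methyl centre is epimerisable at the enamine, iminium and ketone stages and is driven axial by A(1,3) strain (first against the pyrrolidine ring, finally against the C1 substituent), which places it cis to the equatorial isopropyl group fixed by carvone (8S), while C4a settles trans to the isopropyl group and C3 stays a mixture, both being erased in step 4.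

Step 4
Reactants: 8 bis-octalone
Product: 10 (5S,5'S,8S,8'S)-3,3',8,8'-tetramethyl-5,5'-di(propan-2-yl)-5,5',6,6',7,7',8,8'-octahydro-[1,1'-binaphthalene]-2,2'-diol (CNP0152871.1), via bis-dienone 9 (not isolated)
Conditions: Pd(OCOCF3)2 (10 mol%), 2-(dimethylamino)pyridine (20 mol%), TsOH·H2O (40 mol%), O2 (1 atm), DMSO, 80 °C
Reagents that add atoms: none
Why: Aerobic palladium-catalysed dehydrogenation of a cyclohexenone to a phenol (Stahl-type): a divalent-palladium enolate forms at C3, β-hydride elimination from C4 gives the cross-conjugated dienone, and its 4a-H tautomerises to the phenol, so the C1–C1' bond becomes the biaryl axis, the C5 and C8 centres are untouched, and the C3 and C4a centres disappear.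

## Compound list

1 | (R)-(−)-carvone, (5R)-2-methyl-5-(prop-1-en-2-yl)cyclohex-2-en-1-one | CC1=CC[C@H](CC1=O)C(C)=C | starting material
2 | (2RS,5R)-2-methyl-5-(propan-2-yl)cyclohexan-1-one (tetrahydrocarvone, C2 epimer mixture) | CC1CC[C@H](CC1=O)C(C)C | intermediate
3 | 3-methylbut-3-en-2-one (methyl isopropenyl ketone) | CC(=O)C(C)=C | starting material
4 | lithium 3-methylbuta-1,3-dien-2-olate (not isolated) | [Li+].[O-]C(=C)C(C)=C | intermediate
5 | 2,7-dimethylocta-1,7-diene-3,6-dione | C=C(C)C(=O)CCC(=O)C(C)=C | intermediate
6 | 1-[(3S,6S)-6-methyl-3-(propan-2-yl)cyclohex-1-en-1-yl]pyrrolidine (methyl pseudoaxial, cis to isopropyl; not isolated) | C[C@H]1CC[C@H](C=C1N2CCCC2)C(C)C | intermediate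
7 | 2,2'-(2,7-dimethyl-3,6-dioxooctane-1,8-diyl)bis[(3S)-6-methyl-3-(propan-2-yl)cyclohexan-1-one] (other centres epimeric; not isolated) | CC1CC[C@@H](C(C)C)C(CC(C)C(=O)CCC(=O)C(C)CC2[C@H](C(C)C)CCC(C)C2=O)C1=O | intermediate
8 | (4aS,4a'S,5S,5'S,8S,8'S)-3,3',8,8'-tetramethyl-5,5'-di(propan-2-yl)-4,4',4a,4a',5,5',6,6',7,7',8,8'-dodecahydro-[1,1'-binaphthalene]-2,2'(3H,3'H)-dione (C3/C3' epimeric) | O=C1C(C)C[C@H]2[C@H](C(C)C)CC[C@H](C)C2=C1C1=C2[C@@H](C)CC[C@@H](C(C)C)[C@@H]2CC(C)C1=O | intermediate
9 | (4aR,4a'R,5S,5'S,8S,8'S)-3,3',8,8'-tetramethyl-5,5'-di(propan-2-yl)-5,5',6,6',7,7',8,8'-octahydro-[1,1'-binaphthalene]-2,2'(4aH,4a'H)-dione (drawn with both halves at the dienone stage; not isolated) | O=C1C(C)=C[C@H]2[C@H](C(C)C)CC[C@H](C)C2=C1C1=C2[C@@H](C)CC[C@@H](C(C)C)[C@@H]2C=C(C)C1=O | intermediate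
10 | (5S,5'S,8S,8'S)-3,3',8,8'-tetramethyl-5,5'-di(propan-2-yl)-5,5',6,6',7,7',8,8'-octahydro-[1,1'-binaphthalene]-2,2'-diol | Cc1cc2c(c(-c3c(O)c(C)cc4c3[C@@H](C)CC[C@H]4C(C)C)c1O)[C@@H](C)CC[C@H]2C(C)C | target

## Step count and risks

Total steps: 4. Longest linear sequence: 3 (steps 1, 3, 4); step 2 is the one-step convergent branch.

Steps most likely to fail, in order: step 3, step 4, step 2.

**Step 3 (double annulation).** The risks are sluggish enamine addition to the α-methyl enones, cyclopentenone or furan formation from the 1,4-diketone, and incomplete control of the C8 methyl centre. A mixture at C8 can first be equilibrated with CH3ONa in CH3OH. The fallback sets out from 2 and comes back at 10, and it makes the biaryl bond last instead of carrying it through. Ketone 2 is converted to enamine 6 as before and annulated with the simple enone 3 (dioxane, reflux; then AcOH, CH3CO2Na, H2O). This gives the monomeric octalone (3RS,4aS,5S,8S)-3,8-dimethyl-5-(propan-2-yl)-4,4a,5,6,7,8-hexahydronaphthalen-2(3H)-one F2. The aerobic palladium dehydrogenation of step 4 then gives (5S,8S)-3,8-dimethyl-5-(propan-2-yl)-5,6,7,8-tetrahydronaphthalen-2-ol F3, where any C8 epimer is removed by chromatography. Oxidative phenol coupling at the only free ortho position (di-tert-butyl peroxide, chlorobenzene, reflux) gives 10.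

**Step 4 (double aromatisation).** The risks are slow enolate formation at the tertiary C3–H of a crowded tetrasubstituted enone and binding of the biphenol product to palladium. The fallback sets out from 8 and comes back at 10, and it replaces catalytic dehydrogenation by regiospecific α'-functionalisation and elimination. Kinetic double deprotonation at C3/C3' (LiN(iPr)2, THF, −78 °C) and trapping with PhSeBr gives (4aS,4a'S,5S,5'S,8S,8'S)-3,3',8,8'-tetramethyl-3,3'-bis(phenylselanyl)-5,5'-di(propan-2-yl)-4,4',4a,4a',5,5',6,6',7,7',8,8'-dodecahydro-[1,1'-binaphthalene]-2,2'(3H,3'H)-dione F4. Oxidation with H2O2 and pyridine in CH2Cl2 (0 °C to rt) triggers selenoxide syn-elimination to the dienone stage 9, which tautomerises to 10. An exocyclic-methylene isomer, if formed, aromatises to the same phenol with a trace of acid.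

**Step 2 (oxidative enolate dimerisation).** The risks are anionic polymerisation of the enone and a modest coupling yield. The fallback sets out from 3 and comes back at 5, and it replaces the copper-mediated radical coupling by a polar umpolung coupling of an isolated silyl enol ether. Enone 3 is converted (LiN(iPr)2, Me3SiCl, THF, −78 °C) to trimethyl[(3-methylbuta-1,3-dien-2-yl)oxy]silane F1, which is distilled. Treatment with iodosylbenzene (0.5 equiv) and BF3·OEt2 in CH2Cl2 at −40 °C turns one molecule into an α-keto iodonium electrophile that is captured by a second molecule, giving 5.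

## Further compounds

F1 | step 2 | trimethyl[(3-methylbuta-1,3-dien-2-yl)oxy]silane | C=C(C)C(=C)O[Si](C)(C)C
F2 | step 3 | (3RS,4aS,5S,8S)-3,8-dimethyl-5-(propan-2-yl)-4,4a,5,6,7,8-hexahydronaphthalen-2(3H)-one | O=C1C(C)C[C@H]2[C@H](C(C)C)CC[C@H](C)C2=C1
F3 | step 3 | (5S,8S)-3,8-dimethyl-5-(propan-2-yl)-5,6,7,8-tetrahydronaphthalen-2-ol | Cc1cc2c(cc1O)[C@@H](C)CC[C@H]2C(C)C
F4 | step 4 | (4aS,4a'S,5S,5'S,8S,8'S)-3,3',8,8'-tetramethyl-3,3'-bis(phenylselanyl)-5,5'-di(propan-2-yl)-4,4',4a,4a',5,5',6,6',7,7',8,8'-dodecahydro-[1,1'-binaphthalene]-2,2'(3H,3'H)-dione | O=C1C(C)([Se]c3ccccc3)C[C@H]2[C@H](C(C)C)CC[C@H](C)C2=C1C1=C2[C@@H](C)CC[C@@H](C(C)C)[C@@H]2CC(C)([Se]c3ccccc3)C1=O
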